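**Strategy.** Everything rests on disconnecting the lower pyran ring (ring E) at O1–C2 and deleting C2, which leads back to a deoxybenzoin: ring D–CH2–C(=O)–ring F with a free ortho phenol. The feature exploited is C4 of ring E, benzylic to ring F: carried as a ketone, it acidifies C3, turns the incoming formaldehyde carbon into the terminus of an enone, and holds the phenol by a hydrogen bond. In one operation C2 is inserted and the phenol oxygen closes ring E 6-endo to the isoflavanone. The ketone then allows a dynamic kinetic transfer hydrogenation to set C3 and leaves in the final hydrogenolysis. The upper trans-diarylchroman comes from an aminocatalytic ortho-quinone methide annulation.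

Key step: step 9

Remark on the structure: the upper chroman (benzo ring A, pyran ring C, aryl ring B on C3) is read from the SMILES as (3R,4S), which is 3,4-trans. The central benzene is ring D. The lower chroman (pyran ring E, benzo ring F) is (3R). Rotation about the bonds from ring D to its two sp3 carbons is taken as free, so atropisomers are not considered. In names, U = (3R,4S)-7-(benzyloxy)-3-[2-(benzyloxy)-4,5-dimethoxyphenyl]-3,4-dihydro-2H-chromen-4-yl.

**Route**

Step 1
Reactants: 1 2-hydroxy-4,5-dimethoxybenzaldehyde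
Product: 2 2-(benzyloxy)-4,5-dimethoxybenzaldehyde
Conditions: BnBr, K2CO3, DMF, 60 °C
Reagents that add atoms: benzyl bromide, BrCc1ccccc1
Why: Williamson etherification of the chelated ortho phenol should proceed cleanly and masks the ring B hydroxyl as a hydrogenolysable ether.

Step 2
Reactants: 2 2-(benzyloxy)-4,5-dimethoxybenzaldehyde
Product: 4 [2-(benzyloxy)-4,5-dimethoxyphenyl]acetaldehyde, via enol ether 3 (not isolated)
Conditions: Ph3P(CH2OMe)Cl, KOtBu, THF, 0 °C to rt; then 2 M HCl, THF, rt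
Reagents that add atoms: (methoxymethyl)triphenylphosphonium chloride, COC[P+](c1ccccc1)(c1ccccc1)c1ccccc1.[Cl-]; water, O
Why: Wittig methoxymethylenation followed by acid hydrolysis of the enol ether is the standard one-carbon homologation of an aryl aldehyde to an arylacetaldehyde, and the sensitive product is used crude at once.

Step 3
Reactants: 5 3-bromo-5-methoxyphenol
Product: 6 (3-bromo-5-methoxyphenoxy)tri(propan-2-yl)silane
Conditions: i-Pr3SiCl, imidazole, DMF, rt
Reagents that add atoms: chlorotri(propan-2-yl)silane, CC(C)[Si](Cl)(C(C)C)C(C)C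
Why: Silylation of the phenol installs a bulky, non-coordinating group that distinguishes this oxygen from the methoxy group and steers the metalation of step 4.

Step 4
Reactants: 6 (3-bromo-5-methoxyphenoxy)tri(propan-2-yl)silane; 7 4-(benzyloxy)-2-hydroxybenzaldehyde
Product: 10 5-(benzyloxy)-2-[{2-bromo-6-methoxy-4-[tri(propan-2-yl)silyloxy]phenyl}(hydroxy)methyl]phenol (racemic), via lithium phenolate 8 (not isolated), via aryllithium 9 (not isolated)
Conditions: 6, LiN(i-Pr)2, THF, −78 °C; then 8 (from 7 and LiN(SiMe3)2, THF, −78 °C), −78 °C; aq NH4Cl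
Reagents that add atoms: none
Why: Directed ortho-metalation should remove the proton flanked by Br and OMe because the silyloxy group shields both of its neighbours, and the aryllithium should add to the aldehyde of the preformed phenolate at −78 °C before loss of LiBr to an aryne can compete; the carbinol centre is erased in step 5.

Step 5
Reactants: 10 the carbinol of step 4; 4 [2-(benzyloxy)-4,5-dimethoxyphenyl]acetaldehyde
Product: 12 (3R,4S)-7-(benzyloxy)-3-[2-(benzyloxy)-4,5-dimethoxyphenyl]-4-{2-bromo-6-methoxy-4-[tri(propan-2-yl)silyloxy]phenyl}-3,4-dihydro-2H-chromen-2-ol (anomer mixture), via ortho-quinone methide 11 (not isolated)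
Conditions: (R)-2-[diphenyl(trimethylsilyloxy)methyl]pyrrolidine (20 mol%), PhCO2H (20 mol%), CHCl3, rt
Reagents that add atoms: none
Why: This is an enamine-catalysed formal [4+2] annulation (Michael addition, then hemiacetalisation) in which acid-promoted dehydration of 10 gives 11, the enamine of 4 with the (R)-catalyst attacks the methide carbon from its unshielded face to set C3 as R, and the 3,4-trans relationship (4S) is both the preferred transition-state outcome and the thermodynamic one because C3 can equilibrate through the open aldehyde.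

Step 6
Reactants: 12 the chroman-2-ol of step 5
Product: 13 (3R,4S)-7-(benzyloxy)-3-[2-(benzyloxy)-4,5-dimethoxyphenyl]-4-{2-bromo-6-methoxy-4-[tri(propan-2-yl)silyloxy]phenyl}-3,4-dihydro-2H-chromene
Conditions: Et3SiH, BF3·OEt2, CH2Cl2, −78 to −20 °C
Reagents that add atoms: none
Why: Ionic hydrogenation should ionise the lactol to the cyclic oxocarbenium ion and reduce it to the C2 methylene without touching C3, C4, the benzyl ethers or the aryl silyl ether.

Step 7
Reactants: 13 the aryl bromide of step 6; 14 1-[2,4-bis(benzyloxy)phenyl]ethan-1-one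
Product: 15 1-[2,4-bis(benzyloxy)phenyl]-2-{2-U-3-methoxy-5-[tri(propan-2-yl)silyloxy]phenyl}ethan-1-one
Conditions: Pd2(dba)3 (2.5 mol%), XPhos (6 mol%), K3PO4, toluene, 100 °C
Reagents that add atoms: none
Why: Palladium-catalysed ketone α-arylation with a bulky biaryl phosphine should couple the methyl ketone enolate with the ortho-substituted aryl bromide, the hindered bromide favouring monoarylation and the weak base sparing the silyl ether.

Step 8
Reactants: 15 the deoxybenzoin of step 7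
Product: 16 1-[4-(benzyloxy)-2-hydroxyphenyl]-2-{2-U-3-methoxy-5-[tri(propan-2-yl)silyloxy]phenyl}ethan-1-one
Conditions: MgBr2·OEt2, toluene–Et2O, 80 °C; H2O
Reagents that add atoms: none
Why: Chelation-controlled debenzylation should cleave only the benzyl ether ortho to the ketone, because MgBr2 binds between the carbonyl and that ether oxygen, leaving the three remote benzyl ethers, the methyl ethers and the silyl ether.

Step 9
Reactants: 16 the ortho-hydroxy deoxybenzoin of step 8
Product: 19 7-(benzyloxy)-3-{2-U-3-methoxy-5-[tri(propan-2-yl)silyloxy]phenyl}-2,3-dihydro-4H-chromen-4-one (both C3 epimers), via Mannich base 17 (not isolated), via enone 18 (not isolated)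
Conditions: (CH2O)n (1.5 equiv), Et2NH, EtOH, 70 °C
Reagents that add atoms: paraformaldehyde, as formaldehyde C=O
Why: Diethylamine and formaldehyde should aminomethylate the C3 methylene of 16, which is acidified by both ring D and the ketone (Mannich reaction); E1cB loss of diethylamine from 17 gives the 2-aryl-1-(2-hydroxyaryl)prop-2-en-1-one 18, and the ring F phenol oxygen, held beside the carbonyl by its hydrogen bond, adds to the terminal CH2 (oxa-Michael addition) to form the O1–C2 bond. The closest known reaction type is the one-pot conversion of 2-hydroxydeoxybenzoins into isoflavanones with paraformaldehyde and a secondary amine. Ring E closes in the 6-endo-trig mode, the only one open to this enone because the acceptor carbon is terminal. The new C3 stereocentre arises by unselective protonation of the ring E enol and is deliberately left as an epimer mixture, since it stays enolisable and is set in step 10. The step needs chemoselectivity for C-aminomethylation at C3 over the aromatic rings and against a second hydroxymethylation of 19: the only free phenol is the acyl-deactivated, chelated one, all other phenols are masked as benzyl or silyl ethers, and formaldehyde is limited to a small excess.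

Step 10
Reactants: 19 the isoflavanone of step 9
Product: 20 (3R,4R)-7-(benzyloxy)-3-{2-U-3-methoxy-5-[tri(propan-2-yl)silyloxy]phenyl}-3,4-dihydro-2H-chromen-4-ol (3,4-cis)
Conditions: RuCl[(R,R)-TsDPEN](p-cymene) (5 mol%), HCO2H/Et3N (5:2), EtOAc, 40 °C
Reagents that add atoms: none
Why: Noyori asymmetric transfer hydrogenation with dynamic kinetic resolution should apply, since Et3N epimerises C3 through the enol faster than reduction and the (R,R)-catalyst reduces only the (3R)-ketone to the (4R)-alcohol, giving the cis-(3R,4R) isomer under catalyst control.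

Step 11
Reactants: 20 the isoflavan-4-ol of step 10
Product: 21 (3R,4R)-7-(benzyloxy)-3-(2-U-5-hydroxy-3-methoxyphenyl)-3,4-dihydro-2H-chromen-4-ol
Conditions: Bu4NF, AcOH, THF, 0 °C
Reagents that add atoms: none
Why: Fluoride-mediated desilylation should cleave the aryl silyl ether selectively, the acetic acid buffer protecting the benzylic alcohol and the benzyl ethers from the phenoxide.

Step 12
Reactants: 21 the phenol of step 11
Product: 22 (3R)-3-{5-hydroxy-2-[(3R,4S)-7-hydroxy-3-(2-hydroxy-4,5-dimethoxyphenyl)-3,4-dihydro-2H-chromen-4-yl]-3-methoxyphenyl}-3,4-dihydro-2H-chromen-7-ol (CNP0266829.1)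
Conditions: H2 (1 atm), Pd/C (10 wt%), EtOAc–EtOH, AcOH (cat.), rt
Reagents that add atoms: none
Why: Catalytic hydrogenolysis should remove the three benzyl ethers and the ring E benzylic C4 hydroxyl (activated by the para oxygen of ring F) in one operation, with no stereocentre involved provided strong acid is avoided so that no isoflav-3-ene forms.

**Compound list**

1 | 2-hydroxy-4,5-dimethoxybenzaldehyde | O=Cc1cc(OC)c(OC)cc1O | starting material
2 | 2-(benzyloxy)-4,5-dimethoxybenzaldehyde | O=Cc1cc(OC)c(OC)cc1OCc1ccccc1 | intermediate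
3 | 1-(benzyloxy)-4,5-dimethoxy-2-(2-methoxyethenyl)benzene (E/Z mixture) | COC=Cc1cc(OC)c(OC)cc1OCc1ccccc1 | intermediate
4 | [2-(benzyloxy)-4,5-dimethoxyphenyl]acetaldehyde | O=CCc1cc(OC)c(OC)cc1OCc1ccccc1 | intermediate
5 | 3-bromo-5-methoxyphenol | COc1cc(O)cc(Br)c1 | starting material
6 | (3-bromo-5-methoxyphenoxy)tri(propan-2-yl)silane | COc1cc(Br)cc(O[Si](C(C)C)(C(C)C)C(C)C)c1 | intermediate
7 | 4-(benzyloxy)-2-hydroxybenzaldehyde | O=Cc1ccc(OCc2ccccc2)cc1O | starting material
8 | lithium 5-(benzyloxy)-2-formylphenolate | [Li+].[O-]c1cc(OCc2ccccc2)ccc1C=O | intermediate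
9 | {2-bromo-6-methoxy-4-[tri(propan-2-yl)silyloxy]phenyl}lithium | [Li]c1c(Br)cc(O[Si](C(C)C)(C(C)C)C(C)C)cc1OC | intermediate
10 | 5-(benzyloxy)-2-[{2-bromo-6-methoxy-4-[tri(propan-2-yl)silyloxy]phenyl}(hydroxy)methyl]phenol (racemic) | OC(c1ccc(OCc2ccccc2)cc1O)c1c(Br)cc(O[Si](C(C)C)(C(C)C)C(C)C)cc1OC | intermediate
11 | 3-(benzyloxy)-6-({2-bromo-6-methoxy-4-[tri(propan-2-yl)silyloxy]phenyl}methylidene)cyclohexa-2,4-dien-1-one | O=C1C=C(OCc2ccccc2)C=CC1=Cc1c(Br)cc(O[Si](C(C)C)(C(C)C)C(C)C)cc1OC | intermediate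
12 | (3R,4S)-7-(benzyloxy)-3-[2-(benzyloxy)-4,5-dimethoxyphenyl]-4-{2-bromo-6-methoxy-4-[tri(propan-2-yl)silyloxy]phenyl}-3,4-dihydro-2H-chromen-2-ol (anomer mixture) | COc1cc(OCc2ccccc2)c([C@@H]2C(O)Oc3cc(OCc4ccccc4)ccc3[C@H]2c2c(OC)cc(O[Si](C(C)C)(C(C)C)C(C)C)cc2Br)cc1OC | intermediate
13 | (3R,4S)-7-(benzyloxy)-3-[2-(benzyloxy)-4,5-dimethoxyphenyl]-4-{2-bromo-6-methoxy-4-[tri(propan-2-yl)silyloxy]phenyl}-3,4-dihydro-2H-chromene | COc1cc(OCc2ccccc2)c([C@@H]2COc3cc(OCc4ccccc4)ccc3[C@H]2c2c(OC)cc(O[Si](C(C)C)(C(C)C)C(C)C)cc2Br)cc1OC | intermediate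
14 | 1-[2,4-bis(benzyloxy)phenyl]ethan-1-one | CC(=O)c1ccc(OCc2ccccc2)cc1OCc1ccccc1 | starting material
15 | 1-[2,4-bis(benzyloxy)phenyl]-2-{2-U-3-methoxy-5-[tri(propan-2-yl)silyloxy]phenyl}ethan-1-one | COc1cc(OCc2ccccc2)c([C@@H]2COc3cc(OCc4ccccc4)ccc3[C@H]2c2c(OC)cc(O[Si](C(C)C)(C(C)C)C(C)C)cc2CC(=O)c2ccc(OCc3ccccc3)cc2OCc2ccccc2)cc1OC | intermediate
16 | 1-[4-(benzyloxy)-2-hydroxyphenyl]-2-{2-U-3-methoxy-5-[tri(propan-2-yl)silyloxy]phenyl}ethan-1-one | COc1cc(OCc2ccccc2)c([C@@H]2COc3cc(OCc4ccccc4)ccc3[C@H]2c2c(OC)cc(O[Si](C(C)C)(C(C)C)C(C)C)cc2CC(=O)c2ccc(OCc3ccccc3)cc2O)cc1OC | intermediate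
17 | 1-[4-(benzyloxy)-2-hydroxyphenyl]-3-(diethylamino)-2-{2-U-3-methoxy-5-[tri(propan-2-yl)silyloxy]phenyl}propan-1-one (both C2 epimers) | COc1cc(OCc2ccccc2)c([C@@H]2COc3cc(OCc4ccccc4)ccc3[C@H]2c2c(OC)cc(O[Si](C(C)C)(C(C)C)C(C)C)cc2C(CN(CC)CC)C(=O)c2ccc(OCc3ccccc3)cc2O)cc1OC | intermediate
18 | 1-[4-(benzyloxy)-2-hydroxyphenyl]-2-{2-U-3-methoxy-5-[tri(propan-2-yl)silyloxy]phenyl}prop-2-en-1-one | COc1cc(OCc2ccccc2)c([C@@H]2COc3cc(OCc4ccccc4)ccc3[C@H]2c2c(OC)cc(O[Si](C(C)C)(C(C)C)C(C)C)cc2C(=C)C(=O)c2ccc(OCc3ccccc3)cc2O)cc1OC | intermediate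
19 | 7-(benzyloxy)-3-{2-U-3-methoxy-5-[tri(propan-2-yl)silyloxy]phenyl}-2,3-dihydro-4H-chromen-4-one (both C3 epimers) | COc1cc(OCc2ccccc2)c([C@@H]2COc3cc(OCc4ccccc4)ccc3[C@H]2c2c(OC)cc(O[Si](C(C)C)(C(C)C)C(C)C)cc2C2COc3cc(OCc4ccccc4)ccc3C2=O)cc1OC | intermediate
20 | (3R,4R)-7-(benzyloxy)-3-{2-U-3-methoxy-5-[tri(propan-2-yl)silyloxy]phenyl}-3,4-dihydro-2H-chromen-4-ol | COc1cc(OCc2ccccc2)c([C@@H]2COc3cc(OCc4ccccc4)ccc3[C@H]2c2c(OC)cc(O[Si](C(C)C)(C(C)C)C(C)C)cc2[C@@H]2COc3cc(OCc4ccccc4)ccc3[C@@H]2O)cc1OC | intermediate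
21 | (3R,4R)-7-(benzyloxy)-3-(2-U-5-hydroxy-3-methoxyphenyl)-3,4-dihydro-2H-chromen-4-ol | COc1cc(OCc2ccccc2)c([C@@H]2COc3cc(OCc4ccccc4)ccc3[C@H]2c2c(OC)cc(O)cc2[C@@H]2COc3cc(OCc4ccccc4)ccc3[C@@H]2O)cc1OC | intermediate
22 | (3R)-3-{5-hydroxy-2-[(3R,4S)-7-hydroxy-3-(2-hydroxy-4,5-dimethoxyphenyl)-3,4-dihydro-2H-chromen-4-yl]-3-methoxyphenyl}-3,4-dihydro-2H-chromen-7-ol | COc1cc(O)c([C@@H]2COc3cc(O)ccc3[C@H]2c2c(OC)cc(O)cc2[C@@H]2COc3cc(O)ccc3C2)cc1OC | target

**Step count.** Total: 12 steps. Longest linear sequence: 10 steps (steps 3 to 12 from 5, or steps 1, 2 and 5 to 12 from 1).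

**Steps most likely to fail**

Step 5. The carbon–carbon bond formation at the methide carbon may be slow because the 2,6-disubstituted ring D shields it, so that self-condensation of aldehyde 4 takes over, or the facial selectivity may be poor. The fallback sets out from 6 and 4 and comes back at 13; it builds C3 by an auxiliary-controlled aldol reaction and closes ring C by an intramolecular Friedel–Crafts alkylation. Lithiation of 6 as in step 4 and a DMF quench would give 2-bromo-6-methoxy-4-[tri(propan-2-yl)silyloxy]benzaldehyde F1. Pinnick oxidation of 4 (NaClO2, NaH2PO4, 2-methylbut-2-ene) would give [2-(benzyloxy)-4,5-dimethoxyphenyl]acetic acid F2, which would be N-acylated onto (4S)-4-benzyl-1,3-oxazolidin-2-one (PivCl, Et3N, LiCl) to give (4S)-4-benzyl-3-{[2-(benzyloxy)-4,5-dimethoxyphenyl]acetyl}-1,3-oxazolidin-2-one F3. The Evans syn-aldol reaction of F3 with F1 (Bu2BOTf, i-Pr2NEt, CH2Cl2, −78 to 0 °C) should give the (2S,3S)-aldol adduct F4, whose α-carbon has the configuration needed at C3. LiBH4 would remove the auxiliary to give the (1S,2R)-2-aryl-1-arylpropane-1,3-diol F5. Mitsunobu etherification of its primary hydroxyl with 3-(benzyloxy)phenol (PPh3, DIAD) would give the aryl ether F6. TFA in CH2Cl2 at −40 °C should then ionise the benzylic alcohol; the cation, stabilised by ring D, is captured by the tethered aryl ether para to its benzyloxy group and anti to the C3 aryl, giving 13.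

Step 10. Reduction may be slow at the congested ketone, catalyst control may be eroded by the bulky chiral ortho substituent on ring D, or ring E may open by retro-oxa-Michael reaction under the basic conditions. The fallback sets out from 19 and comes back at 22; it sets C3 by asymmetric hydrogenation of an alkene instead. NaBH4 (THF–MeOH, 0 °C) would give the epimeric isoflavan-4-ols F7, and TsOH·H2O in toluene at 60 °C would dehydrate them to the isoflav-3-ene F8. Hydrogenation with [Ir(cod)((S)-t-Bu-PHOX)]BArF under H2 (50 bar) in CH2Cl2, or with its enantiomer, whichever delivers hydrogen to the face giving 3R, should give the silyl- and benzyl-protected (3R)-isoflavan F9. Bu4NF with AcOH would give the phenol F10, and hydrogenolysis as in step 12 would give 22.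

Step 9. Aminomethylation may stall at the congested C3 methylene, or over-reaction may set in (a second hydroxymethylation at C3 of the product, aminomethylation of an aromatic ring). The fallback sets out from 16 and comes back at 20; it closes the same O1–C2 bond at the enol ether oxidation level. N,N-Dimethylformamide dimethyl acetal in toluene at 90 °C would give the enaminone F11, which closes by addition of the ring F phenol and loss of dimethylamine to the isoflavone F12. Transfer hydrogenation of F12 with RuCl[(R,R)-TsDPEN](p-cymene) and HCO2H/Et3N should reduce first the C2=C3 bond and then, with dynamic kinetic resolution, the ketone, giving 20.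

**Further compounds**

F1 | step 5 | 2-bromo-6-methoxy-4-[tri(propan-2-yl)silyloxy]benzaldehyde | O=Cc1c(Br)cc(O[Si](C(C)C)(C(C)C)C(C)C)cc1OC
F2 | step 5 | [2-(benzyloxy)-4,5-dimethoxyphenyl]acetic acid | OC(=O)Cc1cc(OC)c(OC)cc1OCc1ccccc1
F3 | step 5 | (4S)-4-benzyl-3-{[2-(benzyloxy)-4,5-dimethoxyphenyl]acetyl}-1,3-oxazolidin-2-one | O=C(Cc1cc(OC)c(OC)cc1OCc1ccccc1)N1[C@@H](Cc2ccccc2)COC1=O
F4 | step 5 | (4S)-4-benzyl-3-[(2S,3S)-2-[2-(benzyloxy)-4,5-dimethoxyphenyl]-3-{2-bromo-6-methoxy-4-[tri(propan-2-yl)silyloxy]phenyl}-3-hydroxypropanoyl]-1,3-oxazolidin-2-one | O=C([C@@H](c1cc(OC)c(OC)cc1OCc1ccccc1)[C@H](O)c1c(Br)cc(O[Si](C(C)C)(C(C)C)C(C)C)cc1OC)N1[C@@H](Cc2ccccc2)COC1=O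
F5 | step 5 | (1S,2R)-2-[2-(benzyloxy)-4,5-dimethoxyphenyl]-1-{2-bromo-6-methoxy-4-[tri(propan-2-yl)silyloxy]phenyl}propane-1,3-diol | OC[C@@H](c1cc(OC)c(OC)cc1OCc1ccccc1)[C@H](O)c1c(Br)cc(O[Si](C(C)C)(C(C)C)C(C)C)cc1OC
F6 | step 5 | (1S,2R)-2-[2-(benzyloxy)-4,5-dimethoxyphenyl]-3-[3-(benzyloxy)phenoxy]-1-{2-bromo-6-methoxy-4-[tri(propan-2-yl)silyloxy]phenyl}propan-1-ol | c1ccccc1COc1cccc(OC[C@@H](c2cc(OC)c(OC)cc2OCc2ccccc2)[C@H](O)c2c(Br)cc(O[Si](C(C)C)(C(C)C)C(C)C)cc2OC)c1
F7 | step 10 | 7-(benzyloxy)-3-{2-U-3-methoxy-5-[tri(propan-2-yl)silyloxy]phenyl}-3,4-dihydro-2H-chromen-4-ol (epimers at C3 and C4) | COc1cc(OCc2ccccc2)c([C@@H]2COc3cc(OCc4ccccc4)ccc3[C@H]2c2c(OC)cc(O[Si](C(C)C)(C(C)C)C(C)C)cc2C2COc3cc(OCc4ccccc4)ccc3C2O)cc1OC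
F8 | step 10 | 7-(benzyloxy)-3-{2-U-3-methoxy-5-[tri(propan-2-yl)silyloxy]phenyl}-2H-chromene | COc1cc(OCc2ccccc2)c([C@@H]2COc3cc(OCc4ccccc4)ccc3[C@H]2c2c(OC)cc(O[Si](C(C)C)(C(C)C)C(C)C)cc2C2=Cc3ccc(OCc4ccccc4)cc3OC2)cc1OC
F9 | step 10 | (3R)-7-(benzyloxy)-3-{2-U-3-methoxy-5-[tri(propan-2-yl)silyloxy]phenyl}-3,4-dihydro-2H-chromene | COc1cc(OCc2ccccc2)c([C@@H]2COc3cc(OCc4ccccc4)ccc3[C@H]2c2c(OC)cc(O[Si](C(C)C)(C(C)C)C(C)C)cc2[C@@H]2COc3cc(OCc4ccccc4)ccc3C2)cc1OC
F10 | step 10 | 3-[(3R)-7-(benzyloxy)-3,4-dihydro-2H-chromen-3-yl]-4-U-5-methoxyphenol | COc1cc(OCc2ccccc2)c([C@@H]2COc3cc(OCc4ccccc4)ccc3[C@H]2c2c(OC)cc(O)cc2[C@@H]2COc3cc(OCc4ccccc4)ccc3C2)cc1OC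
F11 | step 9 | 1-[4-(benzyloxy)-2-hydroxyphenyl]-3-(dimethylamino)-2-{2-U-3-methoxy-5-[tri(propan-2-yl)silyloxy]phenyl}prop-2-en-1-one | COc1cc(OCc2ccccc2)c([C@@H]2COc3cc(OCc4ccccc4)ccc3[C@H]2c2c(OC)cc(O[Si](C(C)C)(C(C)C)C(C)C)cc2C(=CN(C)C)C(=O)c2ccc(OCc3ccccc3)cc2O)cc1OC
F12 | step 9 | 7-(benzyloxy)-3-{2-U-3-methoxy-5-[tri(propan-2-yl)silyloxy]phenyl}-4H-chromen-4-one | COc1cc(OCc2ccccc2)c([C@@H]2COc3cc(OCc4ccccc4)ccc3[C@H]2c2c(OC)cc(O[Si](C(C)C)(C(C)C)C(C)C)cc2-c2coc3cc(OCc4ccccc4)ccc3c2=O)cc1OC
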